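**Strategy.** The six-membered ring C1–C2–C3–C4–C5–C8 (bicyclo[3.2.1]octane numbering) is made one carbon short: C3, the enone CH and the only ring atom that carries neither a stereocentre nor a substituent, is left out. This reduces the target to a 7-oxonorbornene whose C2–C4 bond is a silyl enol ether double bond. In the key step dibromocarbene adds across that bond and the strained 1-siloxy-2,2-dibromocyclopropane opens to the 3-bromo enone: the cyclopentene ring grows to the cyclohexenone, C3 is installed and the C2 ketone is unveiled in one operation. The precursor is a 3-methyl-2-silyloxybicyclo[2.2.1]hept-2-en-7-one carrying both aryl groups, assembled by two cuprate additions and a gold-catalysed 5-exo-dig closure.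

Key step: step 6

Remark: locants in the text follow the bicyclo[3.2.1]octane numbering of the target (C1 and C5 bridgeheads, C2 and C8 ketones, C3=C4 enone, C6 and C7 aryl-bearing carbons).
Remark: 1 (sold in both enantiomeric forms), 2, 5, 8 and 16 are taken as purchased; 6, 7, 9, 10 and 11 are carried as both epimers at the silyloxy-bearing side-chain carbon, which becomes sp2 in step 5.

Step 1
Reactants: 1 (S)-4-[(tert-butyldimethylsilyl)oxy]cyclopent-2-en-1-one; 2 (4-methoxyphenyl)magnesium bromide
Product: 4 (S)-4-(4-methoxyphenyl)cyclopent-2-en-1-one, via silyloxy ketone 3 (not isolated)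
Conditions: CuBr·SMe2 (10 mol %), THF, −78 °C; H2O; then DBU (0.2 equiv), CH2Cl2, 0 → 23 °C
Reagents that add atoms: none
Why: Copper-catalysed 1,4-addition of the aryl group should occur anti to the silyloxy group and the β-silyloxy ketone should then lose silanol by E1cB elimination, so that the silyloxy stereocentre controls the new benzylic centre before being erased.

Step 2
Reactants: 4 (S)-4-(4-methoxyphenyl)cyclopent-2-en-1-one; 5 3-(trimethylsilyl)prop-2-ynal
Product: 7 trans-5-{1-[(tert-butyldimethylsilyl)oxy]-3-(trimethylsilyl)prop-2-yn-1-yl}-4-(4-methoxyphenyl)cyclopent-2-en-1-one, via lithium aldolate 6 (not isolated)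
Conditions: LDA, THF, −78 °C; then 5; then TBSOTf, −78 → 0 °C
Reagents that add atoms: tert-butyldimethylsilyl trifluoromethanesulfonate, CC(C)(C)[Si](C)(C)OS(=O)(=O)C(F)(F)F
Why: Kinetic α′-deprotonation, aldol addition anti to the neighbouring 4-methoxyphenyl group and in situ O-silylation of the aldolate should fix the side chain trans to the aryl group, while the carbinol centre is left uncontrolled because step 5 flattens it.

Step 3
Reactants: 7 silyl-protected aldol enone; 8 (3,5-dimethoxyphenyl)magnesium chloride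
Product: 10 triisopropylsilyl enol ether of 3,4-trans-4,5-trans-5-{1-[(tert-butyldimethylsilyl)oxy]prop-2-yn-1-yl}-3-(3,5-dimethoxyphenyl)-4-(4-methoxyphenyl)cyclopentanone (enol double bond C1=C2), via silylalkyne enol ether 9 (not isolated)
Conditions: CuBr·SMe2 (10 mol %), THF, −78 °C; then TIPSOTf, −78 → 0 °C; then K2CO3, MeOH, 0 °C
Reagents that add atoms: triisopropylsilyl trifluoromethanesulfonate, CC(C)[Si](C(C)C)(C(C)C)OS(=O)(=O)C(F)(F)F
Why: Copper-catalysed 1,4-addition should deliver the second aryl group anti to the adjacent 4-methoxyphenyl group (trans-diaryl pair under substrate control), the regiodefined magnesium enolate is trapped by O-silylation, and potassium carbonate in methanol should cleave only the alkynyl C–Si bond.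

Step 4
Reactants: 10 triisopropylsilyl enol ether with terminal alkyne
Product: 11 2-[(tert-butyldimethylsilyl)oxy]-5-endo-(3,5-dimethoxyphenyl)-6-exo-(4-methoxyphenyl)-3-methylidenebicyclo[2.2.1]heptan-7-one
Conditions: [Au(IPr)(NCMe)]SbF6 (5 mol %; IPr = 1,3-bis(2,6-diisopropylphenyl)imidazol-2-ylidene), acetone–H2O (20:1), 23 °C
Reagents that add atoms: none
Why: Conia-ene-type 5-exo-dig carbocyclisation of the silyl enol ether onto the gold-activated alkyne should close the norbornan-7-one, and because the tether sits on the ring face opposite the 4-methoxyphenyl group the new C–C bond can only form syn to the 3,5-dimethoxyphenyl group, which thereby becomes endo.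

Step 5
Reactants: 11 methylidene norbornanone
Product: 12 2-[(tert-butyldimethylsilyl)oxy]-5-endo-(3,5-dimethoxyphenyl)-6-exo-(4-methoxyphenyl)-3-methylbicyclo[2.2.1]hept-2-en-7-one
Conditions: [Ir(cod)(PMePh2)2]PF6 (3 mol %, pre-activated with H2), THF, 23 °C
Reagents that add atoms: none
Why: Iridium hydride-catalysed 1,3-hydrogen shift (isomerisation of an allyl silyl ether to a silyl enol ether) should move the exocyclic double bond into the ring next to oxygen and remove the epimeric carbinol centre.

Step 6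
Reactants: 12 norbornenyl silyl enol ether
Product: 14 3-bromo-6-endo-(3,5-dimethoxyphenyl)-7-exo-(4-methoxyphenyl)-4-methylbicyclo[3.2.1]oct-3-ene-2,8-dione, via dibromocyclopropane 13 (not isolated)
Conditions: CHBr3, KOtBu, pentane, −30 °C; filtration; then toluene, 80 °C
Reagents that add atoms: bromoform, BrC(Br)Br
Why: Dibromocarbene, formed by α-elimination from bromoform, should add in a concerted [2+1] fashion to the electron-rich tetrasubstituted silyl enol ether; on warming, the 1-siloxy-2,2-dibromocyclopropane 13 ionises one C–Br bond with disrotatory cleavage of the former C=C σ-bond, and the 2-bromo-1-siloxyallyl cation gives up its silyl group to bromide to leave the α-bromo enone. The closest known reaction type is the dihalocarbene one-carbon ring enlargement of cyclic silyl enol ethers to 2-halocycloalk-2-enones. The only ring closed is the transient cyclopropane (cheletropic three-ring closure); the six-membered ring is not closed but grows out of the five-membered enol ether ring by insertion of the carbene carbon between C2 and C4. No stereocentre is created in 14; the two transient cyclopropane centres are set by attack on the exo face, syn to the one-carbon ketone bridge, because the endo face is shielded by the endo 3,5-dimethoxyphenyl group. The step needs chemoselectivity for the enol ether over the arenes and the ketone, which the electrophilic carbene secures by choosing the most electron-rich π bond, and regioselective opening, which the siloxy donor secures by stabilising the allyl cation; the base is filtered off before warming so that the non-enolisable 1,3-diketone of 14 never meets tert-butoxide.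

Step 7
Reactants: 14 bromo enone
Product: 15 6-endo-(3,5-dimethoxyphenyl)-7-exo-(4-methoxyphenyl)-4-methylbicyclo[3.2.1]oct-3-ene-2,8-dione
Conditions: Pd(PPh3)4 (5 mol %), HCO2H, Et3N, DMF, 60 °C
Reagents that add atoms: none
Why: Palladium-catalysed hydrogenolysis of the vinyl bromide with formate (oxidative addition, decarboxylation to the hydride, reductive elimination) should replace bromine by hydrogen without affecting the enone or the stereocentres.

Step 8
Reactants: 15 methyl enone; 16 4-methoxybenzaldehyde dimethyl acetal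
Product: 19 6-endo-(3,5-dimethoxyphenyl)-7-exo-(4-methoxyphenyl)-4-[(E)-2-(4-methoxyphenyl)ethenyl]bicyclo[3.2.1]oct-3-ene-2,8-dione, via silyl dienol ether 17 (not isolated), via methoxy adduct 18 (not isolated)
Conditions: TBSOTf, Et3N, CH2Cl2, 0 °C; then 16, TMSOTf (10 mol %), −78 °C; then DBU, 23 °C
Reagents that add atoms: none
Why: Soft enolisation can only occur at the C4 methyl group (both α-carbons are bridgeheads), the resulting dienol ether should add through its γ-carbon to the acetal-derived oxocarbenium ion (vinylogous Mukaiyama aldol reaction), and E1cB loss of methanol should give the E-configured styryl dienone as the thermodynamically favoured isomer.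

Step 9
Reactants: 19 tetra-O-methyl derivative of the target
Product: 20 target
Conditions: BBr3, CH2Cl2, −78 → 0 °C; then H2O
Reagents that add atoms: none
Why: Boron tribromide should cleave all four aryl methyl ethers (Lewis acid-mediated O-demethylation) while the stereocentres stay intact because neither bridgehead can enolise.

**Compound list**

1 | (S)-4-[(tert-butyldimethylsilyl)oxy]cyclopent-2-en-1-one | O=C1C=C[C@@H](O[Si](C)(C)C(C)(C)C)C1 | starting material
2 | (4-methoxyphenyl)magnesium bromide | COc1ccc([Mg]Br)cc1 | starting material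
3 | (3R,4S)-4-[(tert-butyldimethylsilyl)oxy]-3-(4-methoxyphenyl)cyclopentan-1-one (3,4-trans; not isolated) | O=C1C[C@H](c2ccc(OC)cc2)[C@@H](O[Si](C)(C)C(C)(C)C)C1 | intermediate
4 | (S)-4-(4-methoxyphenyl)cyclopent-2-en-1-one | O=C1C=C[C@@H](c2ccc(OC)cc2)C1 | intermediate
5 | 3-(trimethylsilyl)prop-2-ynal | O=CC#C[Si](C)(C)C | starting material
6 | lithium alkoxide of trans-5-[1-hydroxy-3-(trimethylsilyl)prop-2-yn-1-yl]-4-(4-methoxyphenyl)cyclopent-2-en-1-one (both carbinol epimers; not isolated) | O=C1C=C[C@@H](c2ccc(OC)cc2)[C@@H]1C(O[Li])C#C[Si](C)(C)C | intermediate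
7 | trans-5-{1-[(tert-butyldimethylsilyl)oxy]-3-(trimethylsilyl)prop-2-yn-1-yl}-4-(4-methoxyphenyl)cyclopent-2-en-1-one (both epimers at the silyloxy carbon) | O=C1C=C[C@@H](c2ccc(OC)cc2)[C@@H]1C(O[Si](C)(C)C(C)(C)C)C#C[Si](C)(C)C | intermediate
8 | (3,5-dimethoxyphenyl)magnesium chloride | COc1cc(OC)cc([Mg]Cl)c1 | starting material
9 | {[5-{1-[(tert-butyldimethylsilyl)oxy]-3-(trimethylsilyl)prop-2-yn-1-yl}-3-(3,5-dimethoxyphenyl)-4-(4-methoxyphenyl)cyclopent-1-en-1-yl]oxy}tri(propan-2-yl)silane (3,4-trans, 4,5-trans; not isolated) | CC(C)[Si](C(C)C)(C(C)C)OC1=C[C@H](c2cc(OC)cc(OC)c2)[C@@H](c2ccc(OC)cc2)[C@@H]1C(O[Si](C)(C)C(C)(C)C)C#C[Si](C)(C)C | intermediate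
10 | {[5-{1-[(tert-butyldimethylsilyl)oxy]prop-2-yn-1-yl}-3-(3,5-dimethoxyphenyl)-4-(4-methoxyphenyl)cyclopent-1-en-1-yl]oxy}tri(propan-2-yl)silane (3,4-trans, 4,5-trans) | CC(C)[Si](C(C)C)(C(C)C)OC1=C[C@H](c2cc(OC)cc(OC)c2)[C@@H](c2ccc(OC)cc2)[C@@H]1C(O[Si](C)(C)C(C)(C)C)C#C | intermediate
11 | 2-[(tert-butyldimethylsilyl)oxy]-5-endo-(3,5-dimethoxyphenyl)-6-exo-(4-methoxyphenyl)-3-methylidenebicyclo[2.2.1]heptan-7-one (both C2 epimers) | CC(C)(C)[Si](C)(C)OC1C(=C)[C@H]2C(=O)[C@@H]1[C@H](c1ccc(OC)cc1)[C@H]2c1cc(OC)cc(OC)c1 | intermediate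
12 | 2-[(tert-butyldimethylsilyl)oxy]-5-endo-(3,5-dimethoxyphenyl)-6-exo-(4-methoxyphenyl)-3-methylbicyclo[2.2.1]hept-2-en-7-one | CC(C)(C)[Si](C)(C)OC1=C(C)[C@H]2C(=O)[C@@H]1[C@H](c1ccc(OC)cc1)[C@H]2c1cc(OC)cc(OC)c1 | intermediate
13 | 3,3-dibromo-2-[(tert-butyldimethylsilyl)oxy]-6-endo-(3,5-dimethoxyphenyl)-7-exo-(4-methoxyphenyl)-4-methyltricyclo[3.2.1.0(2,4)]octan-8-one (cyclopropane on the exo face; not isolated) | CC(C)(C)[Si](C)(C)O[C@]12C(Br)(Br)[C@@]1(C)[C@H]3C(=O)[C@@H]2[C@H](c1ccc(OC)cc1)[C@H]3c1cc(OC)cc(OC)c1 | intermediate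
14 | 3-bromo-6-endo-(3,5-dimethoxyphenyl)-7-exo-(4-methoxyphenyl)-4-methylbicyclo[3.2.1]oct-3-ene-2,8-dione | O=C1C(Br)=C(C)[C@H]2C(=O)[C@@H]1[C@H](c1ccc(OC)cc1)[C@H]2c1cc(OC)cc(OC)c1 | intermediate
15 | 6-endo-(3,5-dimethoxyphenyl)-7-exo-(4-methoxyphenyl)-4-methylbicyclo[3.2.1]oct-3-ene-2,8-dione | O=C1C=C(C)[C@H]2C(=O)[C@@H]1[C@H](c1ccc(OC)cc1)[C@H]2c1cc(OC)cc(OC)c1 | intermediate
16 | 4-methoxybenzaldehyde dimethyl acetal | COC(OC)c1ccc(OC)cc1 | starting material
17 | 2-[(tert-butyldimethylsilyl)oxy]-6-endo-(3,5-dimethoxyphenyl)-7-exo-(4-methoxyphenyl)-4-methylidenebicyclo[3.2.1]oct-2-en-8-one (not isolated) | CC(C)(C)[Si](C)(C)OC1=CC(=C)[C@H]2C(=O)[C@@H]1[C@H](c1ccc(OC)cc1)[C@H]2c1cc(OC)cc(OC)c1 | intermediate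
18 | 6-endo-(3,5-dimethoxyphenyl)-4-[2-methoxy-2-(4-methoxyphenyl)ethyl]-7-exo-(4-methoxyphenyl)bicyclo[3.2.1]oct-3-ene-2,8-dione (both epimers at the methoxy carbon; not isolated) | O=C1C=C(CC(OC)c2ccc(OC)cc2)[C@H]2C(=O)[C@@H]1[C@H](c1ccc(OC)cc1)[C@H]2c1cc(OC)cc(OC)c1 | intermediate
19 | 6-endo-(3,5-dimethoxyphenyl)-7-exo-(4-methoxyphenyl)-4-[(E)-2-(4-methoxyphenyl)ethenyl]bicyclo[3.2.1]oct-3-ene-2,8-dione | O=C1C=C(/C=C/c2ccc(OC)cc2)[C@H]2C(=O)[C@@H]1[C@H](c1ccc(OC)cc1)[C@H]2c1cc(OC)cc(OC)c1 | intermediate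
20 | 6-endo-(3,5-dihydroxyphenyl)-7-exo-(4-hydroxyphenyl)-4-[(E)-2-(4-hydroxyphenyl)ethenyl]bicyclo[3.2.1]oct-3-ene-2,8-dione | O=C1C=C(/C=C/c2ccc(O)cc2)[C@H]2C(=O)[C@@H]1[C@H](c1ccc(O)cc1)[C@H]2c1cc(O)cc(O)c1 | target

**Totals.** Total step count: 9. Longest linear sequence: 9 steps (from 1).

**Steps most likely to fail**

Step 4. The closure may divert to the 6-endo-dig mode, or the silyl enol ether may be protodesilylated before C–C bond formation, because the bond has to form next to the aryl group that becomes endo. Fallback, a radical instead of a π-acid closure, setting out from 10 and returning at 11: N-iodosuccinimide should convert 10 into the α-iodo ketone F1; iodine-atom-transfer 5-exo-dig cyclisation (Bu3SnSnBu3, hν, benzene) should give the iodomethylidene norbornanone F2; Bu3SnH/AIBN should then reduce the vinyl iodide to 11.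

Step 5. The double bond may fail to migrate into the strained norbornene position, or the activated iridium hydride may hydrogenate the methylidene group. Fallback, a redox route to the same enol ether type, setting out from 11 and returning at 14: TBAF should give the allylic alcohol F3; MnO2 should oxidise it to the exocyclic enone F4; 1,4-hydrosilylation with Et3SiH and RhCl(PPh3)3 should give the triethylsilyl enol ether F5, which is submitted to the conditions of step 6 to give 14.

Step 6. Carbene capture by the hindered tetrasubstituted enol ether may be slow, so that tert-butoxide attacks the strained bridging ketone or cleaves the enol ether first. Fallback, a base-free one-carbon ring enlargement, setting out from 12 and returning at 15: Simmons–Smith-type cyclopropanation (Et2Zn, CH2I2, CH2Cl2) should give the siloxycyclopropane F6; FeCl3 in DMF should open it oxidatively to the β-chloro ketone F7 (Saegusa–Ito ring expansion); NaOAc in methanol should eliminate hydrogen chloride to give 15, so that step 7 is not needed.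

**Further compounds**

F1 | step 4 | 2-iodo-3,4-trans-4,5-trans-5-{1-[(tert-butyldimethylsilyl)oxy]prop-2-yn-1-yl}-3-(3,5-dimethoxyphenyl)-4-(4-methoxyphenyl)cyclopentan-1-one | O=C1C(I)[C@H](c2cc(OC)cc(OC)c2)[C@@H](c2ccc(OC)cc2)[C@@H]1C(O[Si](C)(C)C(C)(C)C)C#C
F2 | step 4 | 2-[(tert-butyldimethylsilyl)oxy]-5-endo-(3,5-dimethoxyphenyl)-3-(iodomethylidene)-6-exo-(4-methoxyphenyl)bicyclo[2.2.1]heptan-7-one | CC(C)(C)[Si](C)(C)OC1C(=CI)[C@H]2C(=O)[C@@H]1[C@H](c1ccc(OC)cc1)[C@H]2c1cc(OC)cc(OC)c1
F3 | step 5 | 5-endo-(3,5-dimethoxyphenyl)-2-hydroxy-6-exo-(4-methoxyphenyl)-3-methylidenebicyclo[2.2.1]heptan-7-one | OC1C(=C)[C@H]2C(=O)[C@@H]1[C@H](c1ccc(OC)cc1)[C@H]2c1cc(OC)cc(OC)c1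
F4 | step 5 | 5-endo-(3,5-dimethoxyphenyl)-6-exo-(4-methoxyphenyl)-3-methylidenebicyclo[2.2.1]heptane-2,7-dione | O=C1C(=C)[C@H]2C(=O)[C@@H]1[C@H](c1ccc(OC)cc1)[C@H]2c1cc(OC)cc(OC)c1
F5 | step 5 | 5-endo-(3,5-dimethoxyphenyl)-6-exo-(4-methoxyphenyl)-3-methyl-2-[(triethylsilyl)oxy]bicyclo[2.2.1]hept-2-en-7-one | CC[Si](CC)(CC)OC1=C(C)[C@H]2C(=O)[C@@H]1[C@H](c1ccc(OC)cc1)[C@H]2c1cc(OC)cc(OC)c1
F6 | step 6 | 2-[(tert-butyldimethylsilyl)oxy]-6-endo-(3,5-dimethoxyphenyl)-7-exo-(4-methoxyphenyl)-4-methyltricyclo[3.2.1.0(2,4)]octan-8-one | CC(C)(C)[Si](C)(C)O[C@]12C[C@@]1(C)[C@H]3C(=O)[C@@H]2[C@H](c1ccc(OC)cc1)[C@H]3c1cc(OC)cc(OC)c1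
F7 | step 6 | 4-chloro-6-endo-(3,5-dimethoxyphenyl)-7-exo-(4-methoxyphenyl)-4-methylbicyclo[3.2.1]octane-2,8-dione | O=C1CC(C)(Cl)[C@H]2C(=O)[C@@H]1[C@H](c1ccc(OC)cc1)[C@H]2c1cc(OC)cc(OC)c1
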